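Remark on the chemistry: cembrane numbering is used throughout (C1 isopropenyl carbon, C2 ring acetate carbon, C18 the carbon on C4, C19 the methylene on C8). The open-chain aldehyde 24 and the macrocyclic ester 25 were checked atom by atom against the target and need no correction; the CIP letter at C2 is R in 6–8 and 17–24 and S from 25 on only because the priorities of its neighbours change.

## Structural features

The target is a monocyclic cembranoid: one fourteen-membered carbocycle (C1–C14) and no other ring. It carries an isopropenyl group on C1, an acetate on C2, an acetoxymethyl group (C18) on C4, a free hydroxyl on C7, an exocyclic methylene (C19) on C8 and a methyl on C12. C1 (R) and C2 (S) are adjacent and anti; C7 (R) lies five ring bonds from C2 and cannot be controlled from that pair, so the two stereochemical regions have to be set independently. The ring holds two trisubstituted alkenes, C3=C4 with C18 trans to C2 and (E)-C11=C12, beside two 1,1-disubstituted alkenes (C8=C19 and the isopropenyl group). The secondary C2 and primary C18 allylic acetates are sensitive to acid, strong base and zerovalent palladium, the C7 allylic alcohol is easily oxidised, and the 1,5-diene arrays invite acid-induced transannular cyclisation. Of the three oxygens, two must end as acetates and one as a free alcohol, so they must stay differentiated to the end. The real difficulty is closing the fourteen-membered ring with a defined trisubstituted alkene geometry without creating or disturbing a stereocentre. The key step exploits the C18 carbon on C4: at the ester oxidation level C3=C4–C18 is a 2-alkyl-2-enoate, so the ring bond C3=C4 can be made from a C4 phosphonoacetate and a C3 aldehyde, whose normal preference places the ester trans to C2.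

## Logic of the disconnections

29 back to 25. No carbon–carbon bond is cut; only the O2 and O18 acetyl bonds, the O7–H bond and the C18 oxidation level are changed, through 28, 27 and 26. The reason is that an ester at C18 is what activates C4 for olefination, and a silyl ether on O2 and a p-methoxybenzyl ether on O7 keep the three oxygens distinct. The gain is that 25 carries one reducible group and two orthogonal ethers. The demand on steps 19–22 is a clean 1,2-reduction, joint acetylation of O2 and O18 while O7 is still masked, and a final neutral oxidative unmasking of O7 that spares two allylic acetates.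

25 back to 24. The ring bond C3=C4 is cut. It is the only ring bond that is a 2-alkyl-2-enoate double bond, and its geometry is the one a stabilised phosphonate gives. The gain is an open chain whose three stereocentres are already in place and are not touched by the closure. The demand is ring closure at high dilution with the ester trans to C2, under a base mild enough to leave the α-silyloxy aldehyde configurationally intact.

24 back to 20 and 21. The C4–C5 bond is cut, and C3 is taken back from aldehyde to a primary silyl ether through 23 and 22. C4 is the acidic carbon of 21 and C5 is an unhindered primary carbon, so the bond is a plain enolate alkylation. The gain is that the whole phosphonoacetate unit comes from a commercial reagent. The demand is monoalkylation and, later, removal of the primary silyl group of 22 in the presence of the secondary one.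

20 back to 8 and 16. The C9–C10 bond is cut, with a sulfonyl group placed on C10; the O5/O7 benzylidene acetal of 18 is the precursor of the O7 ether and the C5 alcohol of 19. C10 is allylic to C11=C12 and can be made nucleophilic as a sulfone, while C9 belongs to a 2-substituted allyl unit whose two termini are equivalent, so no regiochemical question arises on the electrophile. The gain is two fragments of similar size, one carrying C1 and C2, the other C7. The demand is C-alkylation at C10, then removal of sulfur from 17 without moving or isomerising C11=C12, and regioselective reductive opening of the acetal in 18.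

8 back to 4 and 5. The C1–C2 bond is cut. An (E)-γ-substituted, β-methyl allylboronate adding to an aldehyde creates this bond, both stereocentres in their anti relationship and the isopropenyl group in one event. The gain is that 4 is achiral and 5 is commercial. The demand is retention of the (E)-geometry in 4 and catalyst control of the aldehyde face.

4 back to 1. The C–B bond is traced to the C–O bond of 3, the C–O bond to a C–H bond of the (E)-methyl group of 2, and the C–S bond of 2 to the C–Br bond of 1. The gain is that all ten carbons of C1, C10–C16 and C20, and the (E)-C11=C12 alkene, come from one commercial terpene bromide. The demand is site-selective allylic oxidation of the terminal alkene of 2.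

16 back to 11 and 12. The C7–C8 bond is cut, through 15, 14 and 13. An amine-catalysed acrylate–aldehyde coupling forms this bond and sets C7 while delivering C8 with its methylene (C19) and C9 at the ester level. The p-methoxybenzyl group on O5 of 13 is then moved into an O5/O7 acetal (14), which protects both oxygens with one group. The demand is enantiocontrol at C7 in the coupling.

11 back to 9 and 10. The O–C5 bond is cut: conjugate addition of the alcohol 10 to 9 gives the three-carbon C5–C7 aldehyde. The gain is two bulk chemicals; the demand is only suppression of acrolein polymerisation.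

## Other disconnections considered

Alternative 1: The cut is the C1–C2 ring bond, the bond a geranylgeranyl-type chain would form in nature; macrocyclic alcohol A2 is traced to the open-chain C2 enal A1 ending in a C16 allylic bromide. In the forward step CrCl2 (divalent chromium) turns the bromide of A1 into an allylchromium species that adds through C1 to the aldehyde in a six-membered chair (Nozaki–Hiyama–Kishi-type allylation). That closes the ring, creates C1 and C2 and reveals the isopropenyl group.
- In its favour: one step makes the ring, a C–C bond, two stereocentres and an alkene; the anti relationship of C1 and C2 follows from the chair whichever bromide geometry is used; the reagent tolerates the acetate and silyl ether. A2 already has the 18-acetate, so only acetylation at O2 and desilylation at O7 remain.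
- Against it here: the chair fixes C1 relative to C2 but not the pair relative to C7. Which face pair reacts would have to be decided by a stereocentre five atoms from the aldehyde carbon, so the (1S,2R,7R) diastereomer is a real prospect, and it would form at the last carbon–carbon bond. A1 also needs selective oxidation at C16, C18 and C7/C19 of a linear polyene.
- Comparison, structure: the alternative creates the contiguous centres during ring closure, whereas the chosen plan creates them in the small fragment 7 under catalyst control and closes the ring at a bond that carries no stereocentre.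
- Comparison, mechanism: both closures go through ordered cyclic transition states; the chromium closure is irreversible, the olefination is corrected by reversibility.
- Comparison, step economy: the alternative is the better of the two (one linear chain, two steps after closure instead of four), and its indifference to the bromide geometry is a genuine advantage. The chosen plan is the safer one for absolute configuration.

Alternative 2: The cut is the C14–C1 bond; the fourteen-membered acid A4 is traced to the eighteen-membered lactone A3, in which the carboxyl carbon attached to C14 is esterified with the C16 allylic oxygen. In the forward step KN(SiMe3)2 and Me3SiCl convert A3 into its silyl ketene acetal, which undergoes a [3,3] shift (Ireland–Claisen). This joins C14 to C1, releases the C15=C16 alkene and contracts the ring by four atoms.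
- In its favour: the ring is first closed by lactonisation, a more dependable macrocyclisation than an olefination, and the carbon–carbon bond then forms in a unimolecular pericyclic step that needs no dilution. On ring-closing reliability it is the equal or the better of the chosen plan.
- Against it here: the carboxyl carbon on C14 is not part of the target and must be excised, for example by radical decarboxylation, in a macrocycle holding four alkenes. C1 is created in the rearrangement, its configuration depends on how C2 biases a transition state held inside an eighteen-membered ring, and chair and boat pathways are both open. The base also meets allylic silyl ethers and an allylic ester.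
- Comparison, structure: a stereocentre and a superfluous carbon are introduced at ring formation; the chosen closure introduces neither.
- Comparison, mechanism: concerted and intramolecular against stepwise and reversible; the alternative avoids bimolecular competition.
- Comparison, step economy: the alternative is longer, by the lactone assembly and the removal of the acid.

Alternative 3: The cut is the C9–C10 bond; the 10-phenylsulfonyl macrocycle A6 is traced to the open-chain C10 sulfone A5 with a C9 allylic bromide. In the forward step KN(SiMe3)2 deprotonates C10 and the carbanion displaces the bromide, closing the ring with C1, C2, C7 and both trisubstituted alkenes already in place.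
- In its favour: the C3=C4 geometry can be set and purified at an open-chain stage, which is better than the chosen plan on that point. Direct and allylic-transposed substitution at the 2-substituted allyl bromide give the same product, and no stereocentre that survives is created.
- Against it here: sulfur must afterwards be removed from the macrocycle, where transannular strain may change the site of hydride delivery. C18 has to be carried as a protected alcohol, which costs a reduction and a protection before closure. A strong base acts on a substrate with an allylic bromide and several allylic ethers.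
- Comparison, structure: equal, since neither closure creates a lasting stereocentre.
- Comparison, mechanism: irreversible SN2 alkylation against a reversible addition–elimination that can correct geometry.
- Comparison, step economy: about equal to slightly longer. The chosen plan forms the same C9–C10 bond, but between two fragments (step 11), where a poor coupling costs little material.

Key step: step 18

## Route

Step 1
Reactants: 1 geranyl bromide, (2E)-1-bromo-3,7-dimethylocta-2,6-diene
Product: 2 geranyl phenyl sulfone, (2E)-3,7-dimethyl-1-(phenylsulfonyl)octa-2,6-diene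
Conditions: PhSO2Na, DMF, 0 °C to rt
Reagents that add atoms: sodium benzenesulfinate, [Na+].[O-]S(=O)c1ccccc1
Why: SN2 displacement of the primary allylic bromide by the sulfur of the sulfinate (S-alkylation) keeps the (E)-alkene; the sulfone later makes C10 the nucleophile of the fragment union.

Step 2
Reactants: 2 geranyl phenyl sulfone
Product: 3 (2E,6E)-2,6-dimethyl-8-(phenylsulfonyl)octa-2,6-dien-1-ol
Conditions: SeO2 (cat.), t-BuOOH, salicylic acid (cat.), CH2Cl2, rt
Reagents that add atoms: tert-butyl hydroperoxide, CC(C)(C)OO (terminal oxidant; the new oxygen is relayed through selenium dioxide, O=[Se]=O)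
Why: Allylic oxidation by SeO2 (ene reaction, then [2,3]-sigmatropic shift) attacks the (E)-methyl group of the electron-rich terminal alkene; the alkene next to the sulfonyl group is deactivated.

Step 3
Reactants: 3 (2E,6E)-2,6-dimethyl-8-(phenylsulfonyl)octa-2,6-dien-1-ol
Product: 4 2-[(2E,6E)-2,6-dimethyl-8-(phenylsulfonyl)octa-2,6-dien-1-yl]-4,4,5,5-tetramethyl-1,3,2-dioxaborolane
Conditions: Pd(MeCN)4(BF4)2 (cat.), B2pin2, DMSO/MeOH, rt
Reagents that add atoms: bis(pinacolato)diboron, CC1(C)OB(OC1(C)C)B1OC(C)(C)C(C)(C)O1
Why: Palladium-catalysed borylation of an allylic alcohol: the divalent palladium precatalyst is reduced by the diboron, the alcohol ionises to a π-allyl complex, and B–B transmetalation with reductive elimination places boron on the unsubstituted terminus. The more stable syn complex should give the (E)-allylboronate.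

Step 4
Reactants: 4 the (2E,6E)-allyl pinacol boronate; 5 (tert-butyldimethylsilyloxy)acetaldehyde
Product: 7 (2R,3R,6E)-1-(tert-butyldimethylsilyloxy)-6-methyl-8-(phenylsulfonyl)-3-(prop-1-en-2-yl)oct-6-en-2-ol, via pinacol borate ester 6 (not isolated)
Conditions: (R)-TRIP (5 mol %), 4 Å MS, toluene, −30 °C; then aq. NaHCO3
Reagents that add atoms: none
Why: Chiral phosphoric acid-catalysed allylboration through a closed six-membered chair; the (E)-γ-substituent is equatorial, so the C14 chain on C1 and the oxygen on C2 come out anti (C1 R). The catalyst, (R)-3,3′-bis(2,4,6-triisopropylphenyl)-1,1′-binaphthyl-2,2′-diyl hydrogen phosphate, binds a boronate oxygen and the formyl hydrogen and is expected to expose the Re face of 5, which gives C2 the spatial arrangement of the target; aqueous work-up hydrolyses 6.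

Step 5
Reactants: 7 the C2 alcohol
Product: 8 (2R,3R,6E)-1,2-bis(tert-butyldimethylsilyloxy)-6-methyl-8-(phenylsulfonyl)-3-(prop-1-en-2-yl)oct-6-ene
Conditions: TBSOTf, 2,6-lutidine, CH2Cl2, −78 to 0 °C
Reagents that add atoms: tert-butyldimethylsilyl trifluoromethanesulfonate, CC(C)(C)[Si](C)(C)OS(=O)(=O)C(F)(F)F
Why: Silyl triflate silylation of a hindered secondary alcohol; O2 now bears the group it keeps through the ring closure, and the less hindered primary ether on O3 stays selectively removable.

Step 6
Reactants: 9 acrolein; 10 4-methoxybenzyl alcohol
Product: 11 3-(4-methoxybenzyloxy)propanal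
Conditions: ClCH2CO2H (cat.), NaOH (cat.), AcOH (cat.), neat, 40 °C
Reagents that add atoms: none
Why: Oxa-Michael addition of the benzylic alcohol to acrolein under weakly acidic buffering gives the C5–C7 aldehyde with O5 already protected; no stereocentre is involved.

Step 7
Reactants: 11 3-(4-methoxybenzyloxy)propanal; 12 1,1,1,3,3,3-hexafluoropropan-2-yl acrylate
Product: 13 1,1,1,3,3,3-hexafluoropropan-2-yl (3R)-3-hydroxy-5-(4-methoxybenzyloxy)-2-methylidenepentanoate
Conditions: β-isocupreidine (10 mol %), DMF, −55 °C
Reagents that add atoms: none
Why: Enantioselective Morita–Baylis–Hillman reaction: the quinidine-derived amine adds to the activated acrylate, the ammonium enolate adds to the aldehyde (C7–C8 bond), and the phenolic hydroxyl of the catalyst steers proton transfer and elimination. The (R)-adduct is the expected product for unbranched aliphatic aldehydes, which sets C7.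

Step 8
Reactants: 13 the (3R)-hydroxy acrylate
Product: 14 1,1,1,3,3,3-hexafluoropropan-2-yl 2-[(2R,4R)-2-(4-methoxyphenyl)-1,3-dioxan-4-yl]prop-2-enoate
Conditions: DDQ, 4 Å MS, CH2Cl2, 0 °C
Reagents that add atoms: none
Why: Under anhydrous conditions DDQ oxidises the p-methoxybenzyl ether to its oxocarbenium ion, which the 1,3-related C7 hydroxyl captures to give the six-membered p-methoxybenzylidene acetal with both substituents equatorial. One group now protects O5 and O7.

Step 9
Reactants: 14 the acetal ester
Product: 15 2-[(2R,4R)-2-(4-methoxyphenyl)-1,3-dioxan-4-yl]prop-2-en-1-ol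
Conditions: i-Bu2AlH, CH2Cl2, −78 °C
Reagents that add atoms: none
Why: 1,2-Reduction of the activated ester to the primary allylic alcohol (C9); the acetal is not opened by the hydride at this temperature.

Step 10
Reactants: 15 the allylic alcohol
Product: 16 (2R,4R)-4-(3-bromoprop-1-en-2-yl)-2-(4-methoxyphenyl)-1,3-dioxane
Conditions: CBr4, PPh3, 2,6-lutidine, CH2Cl2, 0 °C
Reagents that add atoms: tetrabromomethane, BrC(Br)(Br)Br
Why: Appel bromination of a primary allylic alcohol; on this 2-substituted allyl unit direct and transposed substitution give the same bromide, and the lutidine buffers the acid-sensitive acetal.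

Step 11
Reactants: 8 the bis-silyl sulfone; 16 the allylic bromide
Product: 17 C9–C10 coupled sulfone (C10 epimers): 10-phenylsulfonyl, 2,3-bis(tert-butyldimethylsilyloxy), O5/O7 p-methoxybenzylidene acetal
Conditions: n-BuLi, THF/DMPU, −78 °C; then 16, −78 to −40 °C
Reagents that add atoms: none
Why: Deprotonation α to the sulfonyl group and C-alkylation of the allylic sulfone anion at C10 by the allylic bromide forms the C9–C10 bond. SN2 and SN2′ attack on 16 are degenerate, and the C10 epimers converge in the next step.

Step 12
Reactants: 17 the coupled sulfone
Product: 18 desulfonylated acetal: (11E)-alkene, C10 methylene, 2,3-bis(tert-butyldimethylsilyloxy), O5/O7 p-methoxybenzylidene acetal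
Conditions: Pd(dppp)Cl2 (cat.), LiBHEt3, THF, 0 °C
Reagents that add atoms: none
Why: Palladium-catalysed hydride desulfonylation of an allylic sulfone: zerovalent palladium ionises the C10–S bond and hydride attacks the less substituted C10 terminus of the π-allyl complex, which should keep C11=C12 in place and (E). Silyl ethers and the acetal are inert to the borohydride.

Step 13
Reactants: 18 the acetal
Product: 19 C5 alcohol: 7-(4-methoxybenzyloxy), 2,3-bis(tert-butyldimethylsilyloxy) (C1 R, C2 R, C7 R)
Conditions: i-Bu2AlH, CH2Cl2, −20 to 0 °C
Reagents that add atoms: none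
Why: Regioselective reductive opening of the p-methoxybenzylidene acetal: aluminium coordinates the less hindered O5, that C–O bond breaks and hydride goes to the benzylic carbon. The p-methoxybenzyl group stays on the secondary O7 and the primary C5 alcohol is freed.

Step 14
Reactants: 19 the C5 alcohol
Product: 20 C5 iodide: 7-(4-methoxybenzyloxy), 2,3-bis(tert-butyldimethylsilyloxy)
Conditions: I2, PPh3, imidazole, CH2Cl2, 0 °C to rt
Reagents that add atoms: iodine, II
Why: Appel-type iodination of an unhindered primary alcohol through the alkoxyphosphonium ion and SN2 displacement by iodide; ethers and alkenes are unaffected.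

Step 15
Reactants: 20 the C5 iodide; 21 methyl diethylphosphonoacetate
Product: 22 C4 phosphonoacetate (C4 epimers): methyl 2-(diethoxyphosphoryl) ester, 7-(4-methoxybenzyloxy), 2,3-bis(tert-butyldimethylsilyloxy)
Conditions: NaH, excess 21, DMF, 0 to 60 °C
Reagents that add atoms: none
Why: C-alkylation of the sodium enolate of the phosphonoacetate by a primary iodide forms the C4–C5 bond; an excess of the nucleophile suppresses dialkylation, and the C4 epimers are irrelevant because C4 becomes sp2.

Step 16
Reactants: 22 the bis-silyl phosphonoacetate
Product: 23 C3 alcohol: 2-(tert-butyldimethylsilyloxy), 7-(4-methoxybenzyloxy), C4 phosphonoacetate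
Conditions: HF·pyridine, pyridine, THF, 0 °C
Reagents that add atoms: none
Why: Buffered HF·pyridine cleaves the unhindered primary silyl ether much faster than the secondary one next to the branched C1; the acidic medium avoids 1,2-silyl migration.

Step 17
Reactants: 23 the C3 alcohol
Product: 24 open-chain C3 aldehyde with C4 phosphonoacetate (C4 epimers): 2-(tert-butyldimethylsilyloxy), 7-(4-methoxybenzyloxy)
Conditions: Dess–Martin periodinane, NaHCO3, CH2Cl2, 0 °C to rt
Reagents that add atoms: none
Why: Dess–Martin oxidation under buffered, non-basic conditions gives the α-silyloxy aldehyde without epimerising C2; the crude aldehyde is used at once.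

Step 18
Reactants: 24 the open-chain aldehyde phosphonoacetate
Product: 25 methyl (1R,2S,3E,7R,11E)-2-(tert-butyldimethylsilyloxy)-7-(4-methoxybenzyloxy)cembra-3,8(19),11,15-tetraen-18-oate
Conditions: LiCl, i-Pr2NEt, MeCN (1 mM, slow addition), rt
Reagents that add atoms: none
Why: Intramolecular Horner–Wadsworth–Emmons olefination under soft enolisation: Li+ binds the phosphoryl and ester oxygens of 24 so that the tertiary amine can remove the C4 proton, and the chelated carbanion adds to the C3 aldehyde to give β-oxido phosphonates that close to oxaphosphetanes and expel lithium diethyl phosphate. The closest known reaction type is the LiCl/amine macrocyclisation of ω-formyl 2-alkylphosphonoacetates to fourteen-membered 2-alkylidene esters. The one ring is closed by attack of C4 on the exocyclic carbonyl of C3 (a 14-exo-trig addition) followed by elimination, so the ring bond formed is C3=C4; high dilution and slow addition favour this over bimolecular olefination. No stereocentre is created, and both C4 epimers of 24 converge on the same sp2 carbon. The selectivity needed is the ester trans to C2: addition is reversible for this stabilised α-branched anion, and the oxaphosphetane that keeps the ester away from the bulky α-silyloxy, β-branched C2 substituent collapses faster. That geometry also puts the ring carbons C2 and C5 cis, which a fourteen-membered ring accommodates without strain. The integrity of C2 is secured because the amine is too weak to enolise the α-silyloxy aldehyde at a competitive rate. The C7 ether, the C2 silyl ether and the four alkenes are inert to these conditions.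

Step 19
Reactants: 25 the macrocyclic methyl ester
Product: 26 (1R,2S,3E,7R,11E)-2-(tert-butyldimethylsilyloxy)-7-(4-methoxybenzyloxy)cembra-3,8(19),11,15-tetraen-18-ol
Conditions: i-Bu2AlH, CH2Cl2, −78 °C
Reagents that add atoms: none
Why: 1,2-Reduction of the 2-alkyl-2-enoate to the primary allylic alcohol brings C18 to its final oxidation level; the alkene geometry and both ethers are unaffected.

Step 20
Reactants: 26 the C18 alcohol
Product: 27 (1R,2S,3E,7R,11E)-7-(4-methoxybenzyloxy)cembra-3,8(19),11,15-tetraene-2,18-diol
Conditions: Bu4NF, THF, 0 °C to rt
Reagents that add atoms: none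
Why: Fluoride cleaves the Si–O bond of the secondary allylic silyl ether; the p-methoxybenzyl ether is stable to fluoride.

Step 21
Reactants: 27 the 2,18-diol
Product: 28 (1R,2S,3E,7R,11E)-7-(4-methoxybenzyloxy)cembra-3,8(19),11,15-tetraene-2,18-diyl diacetate
Conditions: Ac2O, pyridine, DMAP (cat.), CH2Cl2, rt
Reagents that add atoms: acetic anhydride, CC(=O)OC(C)=O
Why: DMAP-catalysed acylation of the primary and the secondary allylic alcohol; O7 is still protected, so no selectivity between hydroxyls is needed.

Step 22
Reactants: 28 the diacetate p-methoxybenzyl ether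
Product: 29 (1R,2S,3E,7R,11E)-cembra-3,8(19),11,15-tetraene-2,7,18-triol 2,18-diacetate (target)
Conditions: DDQ, CH2Cl2/pH 7 buffer, 0 °C
Reagents that add atoms: none
Why: Oxidative cleavage of the p-methoxybenzyl ether by DDQ through the benzylic oxocarbenium ion and its hemiacetal; the neutral buffered medium spares the two allylic acetates and frees the C7 hydroxyl without touching C7.

## Compound list

1 | geranyl bromide, (2E)-1-bromo-3,7-dimethylocta-2,6-diene | CC(C)=CCC/C(C)=C/CBr | starting material
2 | geranyl phenyl sulfone, (2E)-3,7-dimethyl-1-(phenylsulfonyl)octa-2,6-diene | CC(C)=CCC/C(C)=C/CS(=O)(=O)c1ccccc1 | intermediate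
3 | (2E,6E)-2,6-dimethyl-8-(phenylsulfonyl)octa-2,6-dien-1-ol | OC/C(C)=C/CC/C(C)=C/CS(=O)(=O)c1ccccc1 | intermediate
4 | 2-[(2E,6E)-2,6-dimethyl-8-(phenylsulfonyl)octa-2,6-dien-1-yl]-4,4,5,5-tetramethyl-1,3,2-dioxaborolane | CC1(C)OB(C/C(C)=C/CC/C(C)=C/CS(=O)(=O)c2ccccc2)OC1(C)C | intermediate
5 | (tert-butyldimethylsilyloxy)acetaldehyde | O=CCO[Si](C)(C)C(C)(C)C | starting material
6 | pinacol borate ester of alcohol 7 (boron on O2) | O=S(=O)(c1ccccc1)C/C=C(\C)CC[C@H](C(=C)C)[C@@H](OB1OC(C)(C)C(C)(C)O1)CO[Si](C)(C)C(C)(C)C | intermediate (not isolated)
7 | (2R,3R,6E)-1-(tert-butyldimethylsilyloxy)-6-methyl-8-(phenylsulfonyl)-3-(prop-1-en-2-yl)oct-6-en-2-ol (carbinol carbon = C2, isopropenyl carbon = C1, sulfonyl carbon = C10) | O=S(=O)(c1ccccc1)C/C=C(\C)CC[C@H](C(=C)C)[C@@H](O)CO[Si](C)(C)C(C)(C)C | intermediate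
8 | (2R,3R,6E)-1,2-bis(tert-butyldimethylsilyloxy)-6-methyl-8-(phenylsulfonyl)-3-(prop-1-en-2-yl)oct-6-ene | O=S(=O)(c1ccccc1)C/C=C(\C)CC[C@H](C(=C)C)[C@@H](O[Si](C)(C)C(C)(C)C)CO[Si](C)(C)C(C)(C)C | intermediate
9 | acrolein | C=CC=O | starting material
10 | 4-methoxybenzyl alcohol | COc1ccc(CO)cc1 | starting material
11 | 3-(4-methoxybenzyloxy)propanal | O=CCCOCc1ccc(OC)cc1 | intermediate
12 | 1,1,1,3,3,3-hexafluoropropan-2-yl acrylate | C=CC(=O)OC(C(F)(F)F)C(F)(F)F | starting material
13 | 1,1,1,3,3,3-hexafluoropropan-2-yl (3R)-3-hydroxy-5-(4-methoxybenzyloxy)-2-methylidenepentanoate | C=C(C(=O)OC(C(F)(F)F)C(F)(F)F)[C@H](O)CCOCc1ccc(OC)cc1 | intermediate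
14 | 1,1,1,3,3,3-hexafluoropropan-2-yl 2-[(2R,4R)-2-(4-methoxyphenyl)-1,3-dioxan-4-yl]prop-2-enoate (cis acetal) | C=C(C(=O)OC(C(F)(F)F)C(F)(F)F)[C@H]1CCO[C@@H](c2ccc(OC)cc2)O1 | intermediate
15 | 2-[(2R,4R)-2-(4-methoxyphenyl)-1,3-dioxan-4-yl]prop-2-en-1-ol | C=C(CO)[C@H]1CCO[C@@H](c2ccc(OC)cc2)O1 | intermediate
16 | (2R,4R)-4-(3-bromoprop-1-en-2-yl)-2-(4-methoxyphenyl)-1,3-dioxane | C=C(CBr)[C@H]1CCO[C@@H](c2ccc(OC)cc2)O1 | intermediate
17 | coupled sulfone (C10 epimers): open chain C3–C2–C1–C14…C5 with 10-phenylsulfonyl, (11E)-alkene, 8(19)-methylene, 2,3-bis(tert-butyldimethylsilyloxy), cis O5/O7 p-methoxybenzylidene acetal (C1 R, C2 R, C7 R) | C=C(CC(S(=O)(=O)c1ccccc1)/C=C(\C)CC[C@H](C(=C)C)[C@@H](O[Si](C)(C)C(C)(C)C)CO[Si](C)(C)C(C)(C)C)[C@H]1CCO[C@@H](c2ccc(OC)cc2)O1 | intermediate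
18 | desulfonylated acetal: as 17 with C10 methylene | C=C(CC/C=C(\C)CC[C@H](C(=C)C)[C@@H](O[Si](C)(C)C(C)(C)C)CO[Si](C)(C)C(C)(C)C)[C@H]1CCO[C@@H](c2ccc(OC)cc2)O1 | intermediate
19 | C5 alcohol: 7-(4-methoxybenzyloxy), 2,3-bis(tert-butyldimethylsilyloxy), (11E), 8(19)-methylene (C1 R, C2 R, C7 R) | C=C(CC/C=C(\C)CC[C@H](C(=C)C)[C@@H](O[Si](C)(C)C(C)(C)C)CO[Si](C)(C)C(C)(C)C)[C@H](OCc1ccc(OC)cc1)CCO | intermediate
20 | C5 iodide: as 19 with iodine on C5 | C=C(CC/C=C(\C)CC[C@H](C(=C)C)[C@@H](O[Si](C)(C)C(C)(C)C)CO[Si](C)(C)C(C)(C)C)[C@H](OCc1ccc(OC)cc1)CCI | intermediate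
21 | methyl diethylphosphonoacetate | COC(=O)CP(=O)(OCC)OCC | starting material
22 | C4 phosphonoacetate (C4 epimers): methyl ester and diethyl phosphonate on C4, 7-(4-methoxybenzyloxy), 2,3-bis(tert-butyldimethylsilyloxy) | C=C(CC/C=C(\C)CC[C@H](C(=C)C)[C@@H](O[Si](C)(C)C(C)(C)C)CO[Si](C)(C)C(C)(C)C)[C@H](OCc1ccc(OC)cc1)CCC(C(=O)OC)P(=O)(OCC)OCC | intermediate
23 | C3 alcohol: as 22 with free primary hydroxyl on C3 and silyl ether on O2 only | C=C(CC/C=C(\C)CC[C@H](C(=C)C)[C@@H](O[Si](C)(C)C(C)(C)C)CO)[C@H](OCc1ccc(OC)cc1)CCC(C(=O)OC)P(=O)(OCC)OCC | intermediate
24 | open-chain C3 aldehyde with C4 phosphonoacetate (C4 epimers): 2-(tert-butyldimethylsilyloxy), 7-(4-methoxybenzyloxy) (C1 R, C2 R, C7 R) | C=C(CC/C=C(\C)CC[C@H](C(=C)C)[C@@H](O[Si](C)(C)C(C)(C)C)C=O)[C@H](OCc1ccc(OC)cc1)CCC(C(=O)OC)P(=O)(OCC)OCC | intermediate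
25 | methyl (1R,2S,3E,7R,11E)-2-(tert-butyldimethylsilyloxy)-7-(4-methoxybenzyloxy)cembra-3,8(19),11,15-tetraen-18-oate | C=C1CC/C=C(\C)CC[C@H](C(=C)C)[C@@H](O[Si](C)(C)C(C)(C)C)/C=C(/C(=O)OC)CC[C@H]1OCc2ccc(OC)cc2 | intermediate
26 | (1R,2S,3E,7R,11E)-2-(tert-butyldimethylsilyloxy)-7-(4-methoxybenzyloxy)cembra-3,8(19),11,15-tetraen-18-ol | C=C1CC/C=C(\C)CC[C@H](C(=C)C)[C@@H](O[Si](C)(C)C(C)(C)C)/C=C(/CO)CC[C@H]1OCc2ccc(OC)cc2 | intermediate
27 | (1R,2S,3E,7R,11E)-7-(4-methoxybenzyloxy)cembra-3,8(19),11,15-tetraene-2,18-diol | C=C1CC/C=C(\C)CC[C@H](C(=C)C)[C@@H](O)/C=C(/CO)CC[C@H]1OCc2ccc(OC)cc2 | intermediate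
28 | (1R,2S,3E,7R,11E)-7-(4-methoxybenzyloxy)cembra-3,8(19),11,15-tetraene-2,18-diyl diacetate | C=C1CC/C=C(\C)CC[C@H](C(=C)C)[C@@H](OC(C)=O)/C=C(/COC(C)=O)CC[C@H]1OCc2ccc(OC)cc2 | intermediate
29 | (1R,2S,3E,7R,11E)-cembra-3,8(19),11,15-tetraene-2,7,18-triol 2,18-diacetate | C=C1CC/C=C(\C)CC[C@H](C(=C)C)[C@@H](OC(C)=O)/C=C(/COC(C)=O)CC[C@H]1O | target

## Step count and least certain steps

Total: 22 steps. Longest linear sequence: 17 steps (steps 1–5 and 11–22; the branch through steps 6–10 and 11–22 is of the same length).

Step 18 (key step). The most likely failure is loss of geometric control at C3=C4, because collapse of the oxaphosphetanes in a macrocyclic setting may not wait for full equilibration; bimolecular olefination is the second risk if dilution is insufficient. The fallback moves geometric control to the aldehyde oxidation level. It sets out from 24: the crude closure product, a mixture of 25 and the (3Z)-macrocyclic ester F1, is reduced with i-Bu2AlH to 26 and the (3Z)-allylic alcohol F2. The mixture is oxidised with MnO2 to the (3Z)-enal F3 and the (3E)-enal F4, and F3 is equilibrated to F4 by reversible conjugate addition of a thiol (cat. PhSH, Et3N). A 2-alkyl-2-enal strongly prefers the formyl group trans to the β-substituent. Luche reduction (NaBH4, CeCl3·7H2O) then returns the route at 26.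

Step 4. The most likely failure is poor facial selectivity: the hindered β,γ-disubstituted boronate reacts slowly, so the uncatalysed racemic pathway can compete, and the α-silyloxy group of 5 may disturb the catalyst–aldehyde hydrogen bond. The fallback replaces catalyst control by a chiral auxiliary on boron and sets out from 3. Palladium-catalysed borylation with B2(OH)4 (Pd(MeCN)4(BF4)2, DMSO/MeOH) gives the allylboronic acid F5. Esterification with diisopropyl (S,S)-tartrate (MgSO4, Et2O) gives the tartrate allylboronate F6, the antipode expected to expose the Re face. Addition to 5 (toluene, 4 Å MS, −78 °C) through the same chair gives the tartrate borate ester F7, whose hydrolysis returns the route at 7.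

Step 7. The most likely failure is slow conversion with erosion of enantioselectivity, because the β-alkoxy aldehyde can lose the benzylic alcohol by amine-induced elimination and the adduct can react with a second aldehyde. The fallback sets C7 by reagent-controlled ketone reduction and sets out from 11. Addition of the vinyllithium made from (2-bromoallyloxy)(tert-butyl)dimethylsilane and t-BuLi gives the racemic allylic alcohol F8. Dess–Martin oxidation gives the α-methylene ketone F9. Corey–Bakshi–Shibata reduction with the (S)-methyl oxazaborolidine and BH3·SMe2, in which the 2-substituted vinyl group acts as the large substituent, gives the (R)-allylic alcohol F10. Anhydrous DDQ closes the p-methoxybenzylidene acetal silyl ether F11, and Bu4NF returns the route at 15.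

Step 12. The most likely failure is allylic transposition or E/Z scrambling of C11=C12, because the π-allyl palladium intermediate can isomerise through its tertiary σ-form before hydride delivery. The fallback replaces π-allyl/hydride chemistry by single-electron reductive cleavage. It sets out from 17 and comes back at 18 directly: Na(Hg), Na2HPO4, MeOH/THF, −20 °C, with protonation of the allyl anion at the less substituted C10. It makes no new compound (F0).

Step 22. The most likely failure is over-oxidation of the liberated C7 allylic alcohol to the enone, because DDQ also abstracts hydride from allylic carbinols. The fallback is a non-oxidative cleavage that sets out from 28 and comes back at 29: MgBr2·OEt2 and Me2S in CH2Cl2, where the Lewis acid activates the benzylic C–O bond and the sulfide captures the benzyl cation. It makes no new compound (F0).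

## Further compounds

F1 | step 18 | methyl (1R,2S,3Z,7R,11E)-2-(tert-butyldimethylsilyloxy)-7-(4-methoxybenzyloxy)cembra-3,8(19),11,15-tetraen-18-oate (ester cis to C2) | C=C1CC/C=C(\C)CC[C@H](C(=C)C)[C@@H](O[Si](C)(C)C(C)(C)C)/C=C(\C(=O)OC)CC[C@H]1OCc2ccc(OC)cc2
F2 | step 18 | (3Z)-isomer of allylic alcohol 26 | C=C1CC/C=C(\C)CC[C@H](C(=C)C)[C@@H](O[Si](C)(C)C(C)(C)C)/C=C(\CO)CC[C@H]1OCc2ccc(OC)cc2
F3 | step 18 | (3Z)-macrocyclic C18 enal, 2-silyl ether, 7-p-methoxybenzyl ether | C=C1CC/C=C(\C)CC[C@H](C(=C)C)[C@@H](O[Si](C)(C)C(C)(C)C)/C=C(\C=O)CC[C@H]1OCc2ccc(OC)cc2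
F4 | step 18 | (3E)-macrocyclic C18 enal, 2-silyl ether, 7-p-methoxybenzyl ether | C=C1CC/C=C(\C)CC[C@H](C(=C)C)[C@@H](O[Si](C)(C)C(C)(C)C)/C=C(/C=O)CC[C@H]1OCc2ccc(OC)cc2
F5 | step 4 | [(2E,6E)-2,6-dimethyl-8-(phenylsulfonyl)octa-2,6-dien-1-yl]boronic acid | OB(O)C/C(C)=C/CC/C(C)=C/CS(=O)(=O)c1ccccc1
F6 | step 4 | diisopropyl (4S,5S)-2-[(2E,6E)-2,6-dimethyl-8-(phenylsulfonyl)octa-2,6-dien-1-yl]-1,3,2-dioxaborolane-4,5-dicarboxylate | CC(C)OC(=O)[C@H]1OB(C/C(C)=C/CC/C(C)=C/CS(=O)(=O)c2ccccc2)O[C@@H]1C(=O)OC(C)C
F7 | step 4 | (S,S)-diisopropyl tartrate borate ester of alcohol 7 | O=S(=O)(c1ccccc1)C/C=C(\C)CC[C@H](C(=C)C)[C@@H](OB1O[C@H](C(=O)OC(C)C)[C@@H](C(=O)OC(C)C)O1)CO[Si](C)(C)C(C)(C)C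
F8 | step 7 | racemic 2-[(tert-butyldimethylsilyloxy)methyl]-5-(4-methoxybenzyloxy)pent-1-en-3-ol | C=C(CO[Si](C)(C)C(C)(C)C)C(O)CCOCc1ccc(OC)cc1
F9 | step 7 | 2-[(tert-butyldimethylsilyloxy)methyl]-5-(4-methoxybenzyloxy)pent-1-en-3-one | C=C(CO[Si](C)(C)C(C)(C)C)C(=O)CCOCc1ccc(OC)cc1
F10 | step 7 | (3R)-2-[(tert-butyldimethylsilyloxy)methyl]-5-(4-methoxybenzyloxy)pent-1-en-3-ol | C=C(CO[Si](C)(C)C(C)(C)C)[C@H](O)CCOCc1ccc(OC)cc1
F11 | step 7 | tert-butyldimethylsilyl ether of 15, (2R,4R)-acetal | C=C(CO[Si](C)(C)C(C)(C)C)[C@H]1CCO[C@@H](c2ccc(OC)cc2)O1
F0 | step 12 | none | none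
F0 | step 22 | none | none
A1 | alternative 1 | open-chain C2 enal with C16 allylic bromide, 18-acetate, 7-tert-butyldimethylsilyl ether (7R; E bromide shown) | O=C/C=C(/COC(C)=O)CC[C@@H](O[Si](C)(C)C(C)(C)C)C(=C)CC/C=C(\C)CC/C=C(\C)CBr
A2 | alternative 1 | (1R,2S,7R) macrocyclic C2 alcohol, 18-acetate, 7-tert-butyldimethylsilyl ether | C=C1CC/C=C(\C)CC[C@H](C(=C)C)[C@@H](O)/C=C(/COC(C)=O)CC[C@H]1O[Si](C)(C)C(C)(C)C
A3 | alternative 2 | eighteen-membered lactone: carboxyl carbon on C14 esterified with O16, 2- and 18-tert-butyldimethylsilyl ethers, 7-p-methoxybenzyl ether | O=C1CC/C(C)=C/CCC(=C)[C@H](OCc2ccc(OC)cc2)CC/C(CO[Si](C)(C)C(C)(C)C)=C\[C@H](O[Si](C)(C)C(C)(C)C)/C=C(\C)CO1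
A4 | alternative 2 | fourteen-membered carbocycle with C14 carboxylic acid (C14 epimers) | C=C1CC/C=C(\C)CC(C(=O)O)[C@H](C(=C)C)[C@@H](O[Si](C)(C)C(C)(C)C)/C=C(/CO[Si](C)(C)C(C)(C)C)CC[C@H]1OCc2ccc(OC)cc2
A5 | alternative 3 | open-chain C10 phenyl sulfone with C9 allylic bromide, 2- and 18-tert-butyldimethylsilyl ethers, 7-p-methoxybenzyl ether | C=C(CBr)[C@H](OCc1ccc(OC)cc1)CC/C(CO[Si](C)(C)C(C)(C)C)=C\[C@H](O[Si](C)(C)C(C)(C)C)[C@@H](C(=C)C)CC/C(C)=C/CS(=O)(=O)c1ccccc1
A6 | alternative 3 | 10-phenylsulfonyl macrocycle (C10 epimers) | C=C1CC(S(=O)(=O)c2ccccc2)/C=C(\C)CC[C@H](C(=C)C)[C@@H](O[Si](C)(C)C(C)(C)C)/C=C(/CO[Si](C)(C)C(C)(C)C)CC[C@H]1OCc2ccc(OC)cc2
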